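Everything rests on closing ring C, the 1,2-dioxane, at its O–C14 bond. C14 is allylic to the exocyclic C13 methylene and must end axial on the trans-fused dioxane–lactone, so its configuration is installed on the open chain and transferred by inversion: the tertiary C17 hydroperoxide, set anti to the C16 oxygen by perhydrolysis of an (E)-derived epoxide, displaces a (14S) allylic chloride in one 6-exo-tet SN2 closure. The precursor is an open-chain chloro hydroxy hydroperoxide carried by a larixol-derived decalin; decalin and side chain are joined at C13–C14 by Nozaki–Hiyama–Kishi coupling, and ring D, the lactone, is closed last by oxidation of the C16/C19 diol.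

Key step: step 18

Remarks: (+)-Larixol is taken as a commercially available natural product. Compounds 1–13 carry labdane locants (C17 = the carbon on C8, C18 = the 4α carbon, C14/C15 = the vinyl carbons that are lost). From 19 on, C14–C19 are the side-chain atoms of the target: C13 carries the exocyclic CH2, C14 is O–O–CH, C16 is the lactone O–CH, C17 is O–O–C(CH3), C19 is the lactone C=O. Rings A and B are the decalin. α/β refer to the usual labdane drawing with the C10 methyl β.

Step 1
Reactants: 1 (+)-larixol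
Product: 2 8α,17-epoxylabd-14-ene-6α,13S-diol
Conditions: mCPBA, NaHCO3, CH2Cl2, 0 °C
Reagents that add atoms: 3-chloroperoxybenzoic acid, O=C(OO)c1cccc(Cl)c1
Why: Prilezhaev epoxidation should take the electron-rich 1,1-disubstituted exocyclic alkene before the vinyl group and from the α face (anti to the axial C10 methyl, guided by hydrogen bonding to the homoallylic 6α-OH), which sets C8 with oxygen α.

Step 2
Reactants: 2 8α,17-epoxylabd-14-ene-6α,13S-diol
Product: 3 8α,17-epoxy-6α-hydroxy-14,15-dinorlabdan-13-one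
Conditions: KMnO4, MgSO4, acetone/H2O, 0 °C to rt
Reagents that add atoms: none
Why: Permanganate cleavage of a tertiary vinyl carbinol (dihydroxylation, glycol cleavage, oxidative decarboxylation of the α-hydroxy acid) is the established degradation of labdane side chains to the C13 methyl ketone, and the epoxide and the hindered secondary alcohol should survive the buffered medium.

Step 3
Reactants: 3 8α,17-epoxy-6α-hydroxy-14,15-dinorlabdan-13-one
Product: 6 6α,18:8α,17-diepoxy-14,15-dinorlabdan-13-one, via 6α-hypoiodite 4 (not isolated), via 4α-iodomethyl alcohol 5 (not isolated)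
Conditions: PhI(OAc)2, I2, NaHCO3, cyclohexane/CH2Cl2, hν (tungsten lamp), 25 °C
Reagents that add atoms: none
Why: In this hypoiodite reaction (Suárez conditions) the 6α-alkoxy radical should abstract hydrogen by 1,5-transfer from the equatorial 4α-methyl group, the only δ C–H within reach (peri, syn-pentane contact), and iodination followed by displacement closes the tetrahydrofuran, so that C4 becomes a stereocenter with the oxidised carbon α.

Step 4
Reactants: 6 6α,18:8α,17-diepoxy-14,15-dinorlabdan-13-one
Product: 7 6α,18-epoxy-14,15-dinorlabdane-8α,13-diol (both C13 epimers)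
Conditions: LiAlH4, THF, 0 to 50 °C
Reagents that add atoms: none
Why: Hydride should open the spiro-epoxide at its CH2 terminus (SN2), which leaves the C8–O bond and hence the 8α-OH/8β-CH3 arrangement untouched, and it reduces the ketone to an alcohol whose configuration does not matter because step 5 re-oxidises it.

Step 5
Reactants: 7 6α,18-epoxy-14,15-dinorlabdane-8α,13-diol
Product: 8 8α-hydroxy-13-oxo-14,15-dinorlabdan-18,6α-olide
Conditions: RuCl3·xH2O (cat.), NaIO4, CCl4/MeCN/H2O, rt
Reagents that add atoms: sodium periodate (oxygen source for RuO4), [Na+].[O-]I(=O)(=O)=O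
Why: RuO4 formed in situ should oxidise the ether CH2 next to oxygen to the γ-lactone (the C6–H position is tertiary and shielded) and the secondary C13 alcohol to the ketone, while the tertiary 8α-OH cannot be oxidised.

Step 6
Reactants: 8 8α-hydroxy-13-oxo-14,15-dinorlabdan-18,6α-olide
Product: 10 methyl 6α,8α-dihydroxy-13-oxo-14,15-dinorlabdan-18-oate, via potassium carboxylate 9 (not isolated)
Conditions: KOH, MeOH/H2O, 50 °C; concentrate, CO2; then MeI, DMF, rt
Reagents that add atoms: potassium hydroxide, [K+].[OH-]; iodomethane, CI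
Why: Saponification opens the strained lactone and SN2 O-methylation of the carboxylate under non-acidic conditions should give the hydroxy ester without a chance to relactonise, and no stereocenter is touched.

Step 7
Reactants: 10 methyl 6α,8α-dihydroxy-13-oxo-14,15-dinorlabdan-18-oate
Product: 11 methyl 13-oxo-6α,8α-bis(triethylsilyloxy)-14,15-dinorlabdan-18-oate
Conditions: TESOTf, 2,6-lutidine, CH2Cl2, −78 to 0 °C
Reagents that add atoms: triethylsilyl trifluoromethanesulfonate, CC[Si](CC)(CC)OS(=O)(=O)C(F)(F)F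
Why: The silyl triflate should silylate both the hindered secondary 6α-OH and the tertiary 8α-OH, which shields them from the base, the oxidant and the chlorinating agent of steps 8, 13 and 15, and any silyl enol ether of the methyl ketone is hydrolysed on aqueous work-up.

Step 8
Reactants: 11 methyl 13-oxo-6α,8α-bis(triethylsilyloxy)-14,15-dinorlabdan-18-oate
Product: 13 terminal enol triflate of 11 (CH2=C(OTf)– at C13), via potassium enolate 12 (not isolated)
Conditions: KN(SiMe3)2, THF, −78 °C; then PhNTf2, −78 to 0 °C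
Reagents that add atoms: N-phenylbis(trifluoromethanesulfonimide), O=S(=O)(N(c1ccccc1)S(=O)(=O)C(F)(F)F)C(F)(F)F
Why: Kinetic deprotonation of the methyl ketone at the unhindered CH3 and O-sulfonylation of the enolate should give the terminal enol triflate, and the C4 ester has no α-hydrogen.

Step 9
Reactants: 14 but-3-yn-1-ol
Product: 15 tert-butyl(but-3-yn-1-yloxy)diphenylsilane
Conditions: TBDPSCl, imidazole, DMF, rt
Reagents that add atoms: tert-butyl(chloro)diphenylsilane, CC(C)(C)[Si](Cl)(c1ccccc1)c1ccccc1
Why: Standard silylation of a primary alcohol; the TBDPS ether is chosen because it should survive the acid of step 17.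

Step 10
Reactants: 15 tert-butyl(but-3-yn-1-yloxy)diphenylsilane
Product: 18 (E)-6-(tert-butyldiphenylsilyloxy)-4-methylhex-3-en-1-ol, via alkenylalane 16 (not isolated), via lithium alanate 17 (not isolated)
Conditions: AlMe3, Cp2ZrCl2 (cat.), CH2Cl2, rt; evaporate; n-BuLi, THF/hexane, −78 °C; ethylene oxide, −78 °C to rt
Reagents that add atoms: trimethylaluminium, C[Al](C)C; oxirane, C1CO1
Why: Negishi zirconium-catalysed carboalumination adds CH3 and Al syn across the alkyne (methyl to the internal carbon), and the derived alanate opens ethylene oxide with retention of the alkene geometry, so the trisubstituted alkene should be E.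

Step 11
Reactants: 18 (E)-6-(tert-butyldiphenylsilyloxy)-4-methylhex-3-en-1-ol
Product: 19 (E)-6-(tert-butyldiphenylsilyloxy)-4-methylhex-3-enal
Conditions: Dess–Martin periodinane, NaHCO3, CH2Cl2, 0 °C (used at once)
Reagents that add atoms: none
Why: Buffered Dess–Martin oxidation should give the β,γ-unsaturated aldehyde under neutral conditions that do not move the alkene into conjugation.

Step 12
Reactants: 13 terminal enol triflate; 19 (E)-6-(tert-butyldiphenylsilyloxy)-4-methylhex-3-enal
Product: 21 allylic alcohol: decalin of 13 whose C13(=CH2) now carries CH(OH)CH2CH=C(CH3)CH2CH2OTBDPS (16E; both C14 epimers), via alkenylchromium dichloride 20 (not isolated)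
Conditions: CrCl2, NiCl2 (cat.), DMF, rt
Reagents that add atoms: none
Why: In this Nozaki–Hiyama–Kishi coupling zerovalent nickel inserts into the C–OTf bond, transmetallation gives the alkenylchromium species, and this adds only to the aldehyde, so the ester and the silyl ethers are tolerated; C14 forms without control and is corrected in steps 13 and 14.

Step 13
Reactants: 21 allylic alcohol (C14 epimers)
Product: 22 α-methylene ketone (C14=O)
Conditions: Dess–Martin periodinane, NaHCO3, CH2Cl2, 0 °C
Reagents that add atoms: none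
Why: Oxidation of the allylic alcohol removes the uncontrolled C14 center under neutral conditions that should leave the skipped C16=C17 alkene in place.

Step 14
Reactants: 22 α-methylene ketone
Product: 23 (14R)-allylic alcohol
Conditions: (S)-Me-CBS (20 mol %), catecholborane, toluene, −78 °C
Reagents that add atoms: none
Why: In this Corey–Bakshi–Shibata reduction the α-substituted alkenyl group acts as the large and the CH2 group as the small substituent, so the (S)-oxazaborolidine should deliver hydride to give the (14R)-alcohol, and catecholborane at low temperature should not hydroborate the alkenes.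

Step 15
Reactants: 23 (14R)-allylic alcohol
Product: 24 (14S)-allylic chloride
Conditions: PPh3, hexachloroacetone, CH2Cl2, −20 to 0 °C
Reagents that add atoms: hexachloroacetone, O=C(C(Cl)(Cl)Cl)C(Cl)(Cl)Cl
Why: Appel-type chlorination with PPh3/hexachloroacetone converts secondary allylic alcohols into chlorides by SN2 attack of chloride on the alkoxyphosphonium ion, which should invert C14 to S without allylic transposition.

Step 16
Reactants: 24 (14S)-allylic chloride
Product: 25 (14S,16S,17S)-14-chloro-16,17-epoxide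
Conditions: L-fructose-derived Shi ketone (30 mol %), KHSO5 (as Oxone), K2CO3, Bu4NHSO4, MeCN/dimethoxymethane/aq. Na2B4O7, 0 °C
Reagents that add atoms: potassium peroxymonosulfate, [K+].[O-]S(=O)(=O)OO
Why: In this Shi epoxidation the chiral dioxirane should take the electron-rich trisubstituted (E)-alkene in preference to the 1,1-disubstituted alkene that the allylic chloride deactivates, and the spiro transition state of the ketone enantiomer derived from L-fructose should give the (16S,17S)-epoxide.

Step 17
Reactants: 25 (14S,16S,17S)-14-chloro-16,17-epoxide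
Product: 26 (14S,16S,17R)-14-chloro-16-hydroxy-17-hydroperoxide
Conditions: H2O2 (ethereal), H3PMo12O40 (cat.), Et2O, 0 °C to rt
Reagents that add atoms: hydrogen peroxide, OO
Why: In this acid-catalysed perhydrolysis H2O2 should attack the tertiary carbon C17, which carries most of the positive charge, from the face opposite to the epoxide oxygen, so that C17 is inverted to R and the hydroperoxide stands anti to the C16 hydroxyl, whose configuration is retained.

Step 18
Reactants: 26 (14S,16S,17R)-14-chloro-16-hydroxy-17-hydroperoxide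
Product: 28 (14R,16S,17R)-1,2-dioxane (ring C closed; 16-OH free; C19 OTBDPS; 6α,8α-bis-OTES), via potassium peroxide 27 (not isolated)
Conditions: KOtBu (1.0 equiv), 18-crown-6, THF (0.005 M), −20 to 0 °C
Reagents that add atoms: none
Why: The base removes the hydroperoxide proton (pKa about 12.5, several units below the C16 alcohol), and the terminal oxygen of peroxide anion 27, an α-effect nucleophile, attacks C14 at the rear of the C–Cl bond, so that ring C closes by a 6-exo-tet SN2 displacement with loss of chloride. The closest known reaction type is the base-mediated intramolecular alkylation of hydroperoxides by halides and sulfonates that is used to make 1,2-dioxanes and 1,2-dioxolanes. C14 is the only new stereocenter and is set by inversion of the (14S)-chloride to 14R, while C16 and C17 are carried over from 26; this puts the C13 substituent on the face that becomes axial when ring D is fused trans, an arrangement that a conformationally controlled closure would not give reliably. The step needs O-alkylation by the peroxide and not by an alkoxide, and SN2 at C14 and not SN2′, E2 or C–C fragmentation of the β-hydroxy hydroperoxide. These are secured by the allylic activation of C14 by the C13 methylene, by the weak basicity of the peroxide anion and the use of one equivalent of base at low temperature, and by ring size, since attack at the methylene terminus would give an eight-membered ring. The tertiary hydroperoxide has no α-hydrogen, which excludes Kornblum–DeLaMare cleavage of the nucleophile, and high dilution should suppress dimerisation.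

Step 19
Reactants: 28 (14R,16S,17R)-1,2-dioxane
Product: 29 tetraol (6α-OH, 8α-OH, 16-OH, 19-OH)
Conditions: HF·pyridine, pyridine/THF, 0 °C to rt
Reagents that add atoms: none
Why: Fluoride-mediated desilylation should remove the primary TBDPS ether and both TES ethers, while the dialkyl peroxide, the methyl ester and the alkene are inert to buffered HF·pyridine.

Step 20
Reactants: 29 tetraol
Product: 32 CNP0162504.1 (target), via C19 aldehyde 30 (not isolated), via lactol 31 (not isolated)
Conditions: TEMPO (20 mol %), PhI(OAc)2, CH2Cl2, rt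
Reagents that add atoms: none
Why: In this oxoammonium-mediated oxidative lactonisation the only primary alcohol should be oxidised to the aldehyde, the C16 hydroxyl (equatorial and gauche to the C17 side chain in the reacting chair) closes the lactol, and a second oxidation gives the trans-fused γ-lactone (ring D), while the secondary C6 and tertiary C8 hydroxyls and the peroxide are left alone and no stereocenter changes.

Compound list
1 | (+)-larixol, labda-8(17),14-diene-6α,13S-diol | C=C[C@@](C)(O)CC[C@@H]1[C@@]2(C)CCCC(C)(C)[C@@H]2[C@@H](O)CC1=C | starting material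
2 | 8α,17-epoxylabd-14-ene-6α,13S-diol | C=C[C@@](C)(O)CC[C@@H]1[C@@]2(C)CCCC(C)(C)[C@@H]2[C@@H](O)C[C@@]1(C3)O3 | intermediate
3 | 8α,17-epoxy-6α-hydroxy-14,15-dinorlabdan-13-one | CC(=O)CC[C@@H]1[C@@]2(C)CCCC(C)(C)[C@@H]2[C@@H](O)C[C@@]1(C3)O3 | intermediate
4 | 6α-hypoiodite of 3 (not isolated) | CC(=O)CC[C@@H]1[C@@]2(C)CCCC(C)(C)[C@@H]2[C@@H](OI)C[C@@]1(C3)O3 | intermediate
5 | 8α,17-epoxy-6α-hydroxy-18-iodo-14,15-dinorlabdan-13-one, the 4α-iodomethyl alcohol (not isolated) | CC(=O)CC[C@@H]1[C@@]2(C)CCC[C@@](C)(CI)[C@@H]2[C@@H](O)C[C@@]1(C3)O3 | intermediate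
6 | 6α,18:8α,17-diepoxy-14,15-dinorlabdan-13-one | CC(=O)CC[C@@H]1[C@@]2(C)CCC[C@@](C)(CO3)[C@@H]2[C@@H]3C[C@@]1(C4)O4 | intermediate
7 | 6α,18-epoxy-14,15-dinorlabdane-8α,13-diol (both C13 epimers) | CC(O)CC[C@@H]1[C@@]2(C)CCC[C@@](C)(CO3)[C@@H]2[C@@H]3C[C@@]1(C)O | intermediate
8 | 8α-hydroxy-13-oxo-14,15-dinorlabdan-18,6α-olide | CC(=O)CC[C@@H]1[C@@]2(C)CCC[C@@](C)(C(=O)O3)[C@@H]2[C@@H]3C[C@@]1(C)O | intermediate
9 | potassium 6α,8α-dihydroxy-13-oxo-14,15-dinorlabdan-18-oate (not isolated) | CC(=O)CC[C@@H]1[C@@]2(C)CCC[C@@](C)(C(=O)[O-])[C@@H]2[C@@H](O)C[C@@]1(C)O.[K+] | intermediate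
10 | methyl 6α,8α-dihydroxy-13-oxo-14,15-dinorlabdan-18-oate | CC(=O)CC[C@@H]1[C@@]2(C)CCC[C@@](C)(C(=O)OC)[C@@H]2[C@@H](O)C[C@@]1(C)O | intermediate
11 | methyl 13-oxo-6α,8α-bis(triethylsilyloxy)-14,15-dinorlabdan-18-oate | CC(=O)CC[C@@H]1[C@@]2(C)CCC[C@@](C)(C(=O)OC)[C@@H]2[C@@H](O[Si](CC)(CC)CC)C[C@@]1(C)O[Si](CC)(CC)CC | intermediate
12 | terminal potassium enolate of 11 (not isolated) | C=C([O-])CC[C@@H]1[C@@]2(C)CCC[C@@](C)(C(=O)OC)[C@@H]2[C@@H](O[Si](CC)(CC)CC)C[C@@]1(C)O[Si](CC)(CC)CC.[K+] | intermediate
13 | terminal enol triflate of 11, CH2=C(OTf)– at C13 | C=C(OS(=O)(=O)C(F)(F)F)CC[C@@H]1[C@@]2(C)CCC[C@@](C)(C(=O)OC)[C@@H]2[C@@H](O[Si](CC)(CC)CC)C[C@@]1(C)O[Si](CC)(CC)CC | intermediate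
14 | but-3-yn-1-ol | C#CCCO | starting material
15 | tert-butyl(but-3-yn-1-yloxy)diphenylsilane | C#CCCO[Si](c1ccccc1)(c1ccccc1)C(C)(C)C | intermediate
16 | [(E)-4-(tert-butyldiphenylsilyloxy)-2-methylbut-1-enyl]dimethylalane (not isolated) | C[Al](C)/C=C(\C)CCO[Si](c1ccccc1)(c1ccccc1)C(C)(C)C | intermediate
17 | lithium butyl[(E)-4-(tert-butyldiphenylsilyloxy)-2-methylbut-1-enyl]dimethylaluminate (not isolated) | [Li+].CCCC[Al-](C)(C)/C=C(\C)CCO[Si](c1ccccc1)(c1ccccc1)C(C)(C)C | intermediate
18 | (E)-6-(tert-butyldiphenylsilyloxy)-4-methylhex-3-en-1-ol | OCC/C=C(\C)CCO[Si](c1ccccc1)(c1ccccc1)C(C)(C)C | intermediate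
19 | (E)-6-(tert-butyldiphenylsilyloxy)-4-methylhex-3-enal | O=CC/C=C(\C)CCO[Si](c1ccccc1)(c1ccccc1)C(C)(C)C | intermediate
20 | alkenylchromium dichloride from 13 (not isolated) | C=C([Cr](Cl)Cl)CC[C@@H]1[C@@]2(C)CCC[C@@](C)(C(=O)OC)[C@@H]2[C@@H](O[Si](CC)(CC)CC)C[C@@]1(C)O[Si](CC)(CC)CC | intermediate
21 | coupled allylic alcohol, 14-OH (both C14 epimers), 16E, C19 OTBDPS, 6α,8α-bis-OTES | C=C(CC[C@@H]1[C@@]2(C)CCC[C@@](C)(C(=O)OC)[C@@H]2[C@@H](O[Si](CC)(CC)CC)C[C@@]1(C)O[Si](CC)(CC)CC)C(O)C/C=C(\C)CCO[Si](c1ccccc1)(c1ccccc1)C(C)(C)C | intermediate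
22 | α-methylene ketone, C14=O, 16E | C=C(CC[C@@H]1[C@@]2(C)CCC[C@@](C)(C(=O)OC)[C@@H]2[C@@H](O[Si](CC)(CC)CC)C[C@@]1(C)O[Si](CC)(CC)CC)C(=O)C/C=C(\C)CCO[Si](c1ccccc1)(c1ccccc1)C(C)(C)C | intermediate
23 | (14R)-allylic alcohol, 16E | C=C(CC[C@@H]1[C@@]2(C)CCC[C@@](C)(C(=O)OC)[C@@H]2[C@@H](O[Si](CC)(CC)CC)C[C@@]1(C)O[Si](CC)(CC)CC)[C@H](O)C/C=C(\C)CCO[Si](c1ccccc1)(c1ccccc1)C(C)(C)C | intermediate
24 | (14S)-allylic chloride, 16E | C=C(CC[C@@H]1[C@@]2(C)CCC[C@@](C)(C(=O)OC)[C@@H]2[C@@H](O[Si](CC)(CC)CC)C[C@@]1(C)O[Si](CC)(CC)CC)[C@@H](Cl)C/C=C(\C)CCO[Si](c1ccccc1)(c1ccccc1)C(C)(C)C | intermediate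
25 | (14S,16S,17S)-14-chloro-16,17-epoxide | C=C(CC[C@@H]1[C@@]2(C)CCC[C@@](C)(C(=O)OC)[C@@H]2[C@@H](O[Si](CC)(CC)CC)C[C@@]1(C)O[Si](CC)(CC)CC)[C@@H](Cl)C[C@@H]1O[C@@]1(C)CCO[Si](c1ccccc1)(c1ccccc1)C(C)(C)C | intermediate
26 | (14S,16S,17R)-14-chloro-16-hydroxy-17-hydroperoxide | C=C(CC[C@@H]1[C@@]2(C)CCC[C@@](C)(C(=O)OC)[C@@H]2[C@@H](O[Si](CC)(CC)CC)C[C@@]1(C)O[Si](CC)(CC)CC)[C@@H](Cl)C[C@H](O)[C@](C)(OO)CCO[Si](c1ccccc1)(c1ccccc1)C(C)(C)C | intermediate
27 | potassium peroxide salt of 26 (not isolated) | C=C(CC[C@@H]1[C@@]2(C)CCC[C@@](C)(C(=O)OC)[C@@H]2[C@@H](O[Si](CC)(CC)CC)C[C@@]1(C)O[Si](CC)(CC)CC)[C@@H](Cl)C[C@H](O)[C@](C)(O[O-])CCO[Si](c1ccccc1)(c1ccccc1)C(C)(C)C.[K+] | intermediate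
28 | (14R,16S,17R)-1,2-dioxane, 16-OH free, C19 OTBDPS, 6α,8α-bis-OTES | C=C(CC[C@@H]1[C@@]2(C)CCC[C@@](C)(C(=O)OC)[C@@H]2[C@@H](O[Si](CC)(CC)CC)C[C@@]1(C)O[Si](CC)(CC)CC)[C@H]1C[C@H](O)[C@@](C)(CCO[Si](c2ccccc2)(c2ccccc2)C(C)(C)C)OO1 | intermediate
29 | tetraol (6α-OH, 8α-OH, 16-OH, 19-OH) | C=C(CC[C@@H]1[C@@]2(C)CCC[C@@](C)(C(=O)OC)[C@@H]2[C@@H](O)C[C@@]1(C)O)[C@H]1C[C@H](O)[C@@](C)(CCO)OO1 | intermediate
30 | C19 aldehyde of 29 (not isolated) | C=C(CC[C@@H]1[C@@]2(C)CCC[C@@](C)(C(=O)OC)[C@@H]2[C@@H](O)C[C@@]1(C)O)[C@H]1C[C@H](O)[C@@](C)(CC=O)OO1 | intermediate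
31 | lactol, C19 hemiacetal with O16 (not isolated) | C=C(CC[C@@H]1[C@@]2(C)CCC[C@@](C)(C(=O)OC)[C@@H]2[C@@H](O)C[C@@]1(C)O)[C@H]1C[C@@H]2OC(O)C[C@@]2(C)OO1 | intermediate
32 | CNP0162504.1 | C=C(CC[C@@H]1[C@@]2(C)CCC[C@@](C)(C(=O)OC)[C@@H]2[C@@H](O)C[C@@]1(C)O)[C@H]1C[C@@H]2OC(=O)C[C@@]2(C)OO1 | target

Total step count: 20. Longest linear sequence: 17 (steps 1–8 and 12–20).

Steps most likely to fail

Step 18. The peroxide anion may be outrun by base-induced cleavage of the β-hydroxy hydroperoxide at C16–C17 or by loss of HCl towards the diene, and the chloride of step 15 may already have suffered allylic transposition. The fallback sets out from ketone 22 and needs no substitution at C14. Shi epoxidation with the same ketone as in step 16 should take the C16=C17 alkene, which the conjugated C13 methylene does not contest, and give the (16S,17S)-epoxy enone F1. H2O2 with catalytic H3PMo12O40 opens it at C17, and the new hydroperoxide adds to the C14 ketone, so that ring C closes at O–C14 as the cyclic peroxyhemiketal F2. Et3SiH with BF3·OEt2 in CH2Cl2 at −78 °C then reduces F2 through the peroxycarbenium ion. Hydride should enter axially on the half-chair that keeps the C16 oxygen pseudoaxial, that is cis to it, which is the C14 configuration of 28, where the fallback comes back to the route. It is two steps shorter than steps 14–18, but its selectivity rests on a conformational preference and not on a stereospecific displacement, which is why it is not the main line.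

Step 3. The spiro-epoxide may be opened or rearranged by iodine and by the acetic acid that is released before the alkoxy radical has done its work. The fallback gives up the epoxide as the mask for C8 and sets out from 2. LiAlH4 in THF should open the epoxide to labd-14-ene-6α,8α,13S-triol F3, and KMnO4 then degrades the side chain to 6α,8α-dihydroxy-14,15-dinorlabdan-13-one F4. MeOH, HC(OMe)3 and PPTS tie the tertiary 8α-OH and the ketone into the cyclic methyl ketal 8α,13-epoxy-13-methoxy-14,15-dinorlabdan-6α-ol F5, which leaves 6α-OH as the only free hydroxyl. The hypoiodite reaction on this acid-tolerant substrate should give the 6α,18-ether F6. RuCl3/NaIO4 in its aqueous acidic medium oxidises the ether to the lactone and hydrolyses the ketal, which comes back to the route at 8.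

Step 20. The hydroxy aldehyde may be slow to close to the strained trans-fused lactol and may then lose the peroxide by β-elimination before the second oxidation. The fallback sets out from 29 and separates oxidation from ring closure. TEMPO/PhI(OAc)2 in MeCN/H2O should take the primary alcohol to the carboxylic acid level and give the seco acid F7. Carboxyl activation with EDC·HCl in CH2Cl2 at 0 °C then closes the γ-lactone onto the C16 hydroxyl, which comes back to the route at 32.

Further compounds
F1 | step 18 | (16S,17S)-16,17-epoxy enone from 22 | C=C(CC[C@@H]1[C@@]2(C)CCC[C@@](C)(C(=O)OC)[C@@H]2[C@@H](O[Si](CC)(CC)CC)C[C@@]1(C)O[Si](CC)(CC)CC)C(=O)C[C@@H]1O[C@@]1(C)CCO[Si](c1ccccc1)(c1ccccc1)C(C)(C)C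
F2 | step 18 | cyclic peroxyhemiketal (14-hydroxy-1,2-dioxane; 16S,17R; C14 epimers) | C=C(CC[C@@H]1[C@@]2(C)CCC[C@@](C)(C(=O)OC)[C@@H]2[C@@H](O[Si](CC)(CC)CC)C[C@@]1(C)O[Si](CC)(CC)CC)C1(O)C[C@H](O)[C@@](C)(CCO[Si](c2ccccc2)(c2ccccc2)C(C)(C)C)OO1
F3 | step 3 | labd-14-ene-6α,8α,13S-triol | C=C[C@@](C)(O)CC[C@@H]1[C@@]2(C)CCCC(C)(C)[C@@H]2[C@@H](O)C[C@@]1(C)O
F4 | step 3 | 6α,8α-dihydroxy-14,15-dinorlabdan-13-one | CC(=O)CC[C@@H]1[C@@]2(C)CCCC(C)(C)[C@@H]2[C@@H](O)C[C@@]1(C)O
F5 | step 3 | 8α,13-epoxy-13-methoxy-14,15-dinorlabdan-6α-ol (C13 epimers) | COC1(C)CC[C@@H]2[C@@]3(C)CCCC(C)(C)[C@@H]3[C@@H](O)C[C@@]2(C)O1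
F6 | step 3 | 6α,18:8α,13-diepoxy-13-methoxy-14,15-dinorlabdane (C13 epimers) | COC1(C)CC[C@@H]2[C@@]3(C)CCC[C@@](C)(CO4)[C@@H]3[C@@H]4C[C@@]2(C)O1
F7 | step 20 | seco acid (16-hydroxy C19 carboxylic acid of the target) | C=C(CC[C@@H]1[C@@]2(C)CCC[C@@](C)(C(=O)OC)[C@@H]2[C@@H](O)C[C@@]1(C)O)[C@H]1C[C@H](O)[C@@](C)(CC(=O)O)OO1
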